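**Retrosynthetic overview**
- Rings: A = ten-membered carbocycle C1–C10; B = furanone (O, C10, C1, C2, C3); C = methylene lactone (O, C6, C7, C11, C12). Removing the side-chain acetonide and then cutting O–C3 and C1–C2 in one retro-step gives an acyclic seco acid (C1 acid chloride, C2 alkyne terminus, C10 silyl ether).
- Enabling feature: the ether oxygen on quaternary C10 lies 1,4 to C3 across the C1 ketone, so ring B is the 5-endo-dig cycloisomer of an α′-oxy ynone. Its C1–C2 bond is also a bond of ring A, and C10 carries no hydrogen, so the closure can neither aromatise nor eliminate.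
- Seco acid: ring C by Pd carbonylative lactonisation of a C11 vinyl bromide onto C6–OH; C6–OH and the C8 ester by Evans–Tishchenko reduction (this installs the 2-methylglycerate); C7–C8 by Evans syn aldol; C5–C6 by Grignard/Weinreb ketone synthesis.
- Stereocentres: C10 from (R)-2-methylglycidol, C4 from the (S)-Roche ester, C2′ from (S)-2-methylglycidol, C7/C8 from the auxiliary, C6 by 1,3-anti hydride delivery.
- Ring order: C first (step 20); then A and B, with the oxa-bridge, together in step 24.

Key step: step 24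

Remark: germacrane numbering is used (C1 ketone, C2, C3 enol-ether carbon, C4 methine, C5, C6 lactone carbinol, C7, C8 ester carbinol, C9, C10 quaternary carbon, C11=C13 methylene, C12 lactone carbonyl, C2′ side-chain carbinol); both enantiomers of 2-methylglycidol are taken to be commercial.

**Fragment A (C8–C10, C1)**

Step 1
Reactants: 1 (R)-2-methylglycidol
Product: 2 (S)-2-methylpent-4-ene-1,2-diol
Conditions: CH2=CHMgBr (3 equiv), CuI (10 mol %), THF, −30 to 0 °C
Reagents that add atoms: vinylmagnesium bromide, C=C[Mg]Br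
Why: Copper-catalysed Grignard opening (SN2) at the unsubstituted epoxide carbon; the quaternary carbinol carbon (future C10) is not touched, so its configuration is that of 1, and the degenerate Payne shift returns the same enantiomer.

Step 2
Reactants: 2 (S)-2-methylpent-4-ene-1,2-diol
Product: 3 (S)-2-methyl-1,2-bis(triethylsilyloxy)pent-4-ene
Conditions: Et3SiOTf (2.5 equiv), 2,6-lutidine, CH2Cl2, −78 to 0 °C
Reagents that add atoms: triethylsilyl trifluoromethanesulfonate, CC[Si](CC)(CC)OS(=O)(=O)C(F)(F)F
Why: Silyl triflate silylation is strong enough for the tertiary alcohol and masks both oxygens for the aldol step; no stereocentre is touched.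

Step 3
Reactants: 3 (S)-2-methyl-1,2-bis(triethylsilyloxy)pent-4-ene
Product: 5 (S)-3-methyl-3,4-bis(triethylsilyloxy)butanal, via ozonide 4 (not isolated)
Conditions: O3, CH2Cl2, −78 °C; then PPh3, −78 °C to rt
Reagents that add atoms: ozone, [O-][O+]=O
Why: Ozonolysis of the only alkene with reductive work-up should give the C8 aldehyde; silyl ethers and the quaternary centre are inert.

**Fragment B and aldol union**

Step 4
Reactants: 6 3-bromobut-3-en-1-ol
Product: 7 3-bromobut-3-enoic acid
Conditions: CrO3, H2SO4, acetone/H2O, 0 °C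
Reagents that add atoms: water, O
Why: Jones oxidation of the primary alcohol through the aldehyde hydrate; the acidic medium avoids base-induced migration of the bromovinyl double bond into conjugation.

Step 5
Reactants: 7 3-bromobut-3-enoic acid; 8 (R)-4-benzyloxazolidin-2-one
Product: 10 (R)-4-benzyl-3-(3-bromobut-3-enoyl)oxazolidin-2-one, via mixed pivalic anhydride 9 (not isolated)
Conditions: t-BuCOCl, Et3N, THF, −20 °C; then LiCl, 8, −20 °C to rt
Reagents that add atoms: none
Why: N-Acylation through the mixed anhydride under LiCl/Et3N conditions is mild enough to keep the β,γ-double bond in place.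

Step 6
Reactants: 10 (R)-4-benzyl-3-(3-bromobut-3-enoyl)oxazolidin-2-one; 5 (S)-3-methyl-3,4-bis(triethylsilyloxy)butanal
Product: 12 syn-aldol imide (2R,3S,5S), via Z-boron enolate 11 (not isolated)
Conditions: Bu2BOTf, i-Pr2NEt, CH2Cl2, −78 to 0 °C; 5, −78 to −10 °C; H2O2, pH 7 buffer, MeOH, 0 °C
Reagents that add atoms: none
Why: Evans syn aldol: the Z-boron enolate reacts through a Zimmerman–Traxler chair on the face away from the benzyl group, so the (R)-auxiliary sets C7 and C8 (syn; 2R,3S in 12) regardless of the remote C10.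

Step 7
Reactants: 12 syn-aldol imide (2R,3S,5S)
Product: 13 (2R,3S,5S)-2-(1-bromoethenyl)-3-hydroxy-N-methoxy-N,5-dimethyl-5,6-bis(triethylsilyloxy)hexanamide
Conditions: MeNHOMe·HCl, AlMe3, THF, −20 to 0 °C
Reagents that add atoms: N,O-dimethylhydroxylamine hydrochloride, CNOC.Cl
Why: Aluminium amide transamidation (Weinreb amide formation), assisted by the free β-hydroxyl, should release the auxiliary without touching C7 or C8.

**Fragment C (C2–C5)**

Step 8
Reactants: 14 methyl (S)-3-hydroxy-2-methylpropanoate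
Product: 15 methyl (S)-3-(tert-butyldimethylsilyloxy)-2-methylpropanoate
Conditions: t-BuMe2SiCl, imidazole, DMF, rt
Reagents that add atoms: tert-butyldimethylsilyl chloride, CC(C)(C)[Si](C)(C)Cl
Why: Standard silylation of the primary alcohol; the C4 stereocentre comes from the chiral pool.

Step 9
Reactants: 15 methyl (S)-3-(tert-butyldimethylsilyloxy)-2-methylpropanoate
Product: 16 (S)-3-(tert-butyldimethylsilyloxy)-2-methylpropanal
Conditions: i-Bu2AlH (1.05 equiv), CH2Cl2, −78 °C; Rochelle salt
Reagents that add atoms: none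
Why: Half-reduction of the ester through the stable tetrahedral aluminate at −78 °C; the α-centre is kept by cold work-up and immediate use.

Step 10
Reactants: 16 (S)-3-(tert-butyldimethylsilyloxy)-2-methylpropanal
Product: 17 (R)-tert-butyl[(4,4-dibromo-2-methylbut-3-en-1-yl)oxy]dimethylsilane
Conditions: CBr4, PPh3, 2,6-lutidine, CH2Cl2, 0 °C
Reagents that add atoms: tetrabromomethane, BrC(Br)(Br)Br
Why: Corey–Fuchs dibromo-olefination (Wittig type) is non-basic, so the α-stereocentre should survive; the descriptor changes only through priorities.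

Step 11
Reactants: 17 (R)-tert-butyl[(4,4-dibromo-2-methylbut-3-en-1-yl)oxy]dimethylsilane
Product: 19 (R)-tert-butyldimethylsilyl ether of 2-methyl-4-(trimethylsilyl)but-3-yn-1-ol, via lithium acetylide 18 (not isolated)
Conditions: n-BuLi (2.1 equiv), THF, −78 °C; Me3SiCl, −78 °C to rt
Reagents that add atoms: chlorotrimethylsilane, C[Si](C)(C)Cl
Why: Second Corey–Fuchs stage (bromine–lithium exchange, Fritsch–Buttenberg–Wiechell shift, deprotonation) and C-silylation of the acetylide; C4 is not involved.

Step 12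
Reactants: 19 (R)-tert-butyldimethylsilyl ether of 2-methyl-4-(trimethylsilyl)but-3-yn-1-ol
Product: 20 (R)-2-methyl-4-(trimethylsilyl)but-3-yn-1-ol
Conditions: CSA (cat.), MeOH, 0 °C
Reagents that add atoms: none
Why: Acid-catalysed methanolysis removes the primary O-silyl group, while the alkynyl C–Si bond is stable to acid.

Step 13
Reactants: 20 (R)-2-methyl-4-(trimethylsilyl)but-3-yn-1-ol
Product: 21 (R)-(4-iodo-3-methylbut-1-yn-1-yl)trimethylsilane
Conditions: I2, PPh3, imidazole, CH2Cl2, 0 °C to rt
Reagents that add atoms: iodine, II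
Why: Appel-type iodination by SN2 at the primary carbon; the adjacent stereocentre is untouched.

**Ketone**

Step 14
Reactants: 13 Weinreb amide; 21 (R)-(4-iodo-3-methylbut-1-yn-1-yl)trimethylsilane
Product: 23 β-hydroxy ketone (4S,7R,8S,10S), via Grignard reagent 22 (not isolated)
Conditions: 21 (3 equiv), Mg, Et2O, rt; then 13, THF, −20 to 0 °C; aq. NH4Cl
Reagents that add atoms: none
Why: Grignard addition to the Weinreb amide stops at the chelated tetrahedral intermediate, and the magnesium alkoxide at C8 should suppress enolisation at C7; the C5–C6 bond is formed without a new stereocentre.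

**Side-chain aldehyde**

Step 15
Reactants: 24 (S)-2-methylglycidol
Product: 25 (S)-3-(benzyloxy)-2-methylpropane-1,2-diol
Conditions: BnOH (5 equiv), NaH (0.3 equiv), 70 °C
Reagents that add atoms: benzyl alcohol, OCc1ccccc1
Why: Base-mediated epoxide opening by benzyl alkoxide at the CH2 terminus; the quaternary centre (future C2′) keeps its pool configuration, again because the Payne shift is degenerate.

Step 16
Reactants: 25 (S)-3-(benzyloxy)-2-methylpropane-1,2-diol
Product: 26 (R)-4-[(benzyloxy)methyl]-2,2,4-trimethyl-1,3-dioxolane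
Conditions: Me2C(OMe)2, PPTS (cat.), CH2Cl2, rt
Reagents that add atoms: 2,2-dimethoxypropane, COC(C)(C)OC
Why: Transacetalisation closes the five-membered acetonide across the 1,2-diol; the descriptor changes only through priorities.

Step 17
Reactants: 26 (R)-4-[(benzyloxy)methyl]-2,2,4-trimethyl-1,3-dioxolane
Product: 27 (R)-(2,2,4-trimethyl-1,3-dioxolan-4-yl)methanol
Conditions: H2 (1 atm), Pd/C, EtOAc, rt
Reagents that add atoms: none
Why: Hydrogenolysis of the benzyl ether is neutral, so the acetonide should not migrate and the centre is not scrambled.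

Step 18
Reactants: 27 (R)-(2,2,4-trimethyl-1,3-dioxolan-4-yl)methanol
Product: 28 (S)-2,2,4-trimethyl-1,3-dioxolane-4-carbaldehyde
Conditions: Dess–Martin periodinane, NaHCO3, CH2Cl2, 0 °C to rt
Reagents that add atoms: none
Why: Dess–Martin oxidation; the aldehyde has no α-hydrogen and is therefore configurationally stable.

**Assembly and end-game**

Step 19
Reactants: 23 β-hydroxy ketone (4S,7R,8S,10S); 28 (S)-2,2,4-trimethyl-1,3-dioxolane-4-carbaldehyde
Product: 29 1,3-anti hydroxy ester (4S,6S,7S,8S,10S,2′S)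
Conditions: 28 (5 equiv), SmI2 (0.3 equiv), THF, −10 °C
Reagents that add atoms: none
Why: Evans–Tishchenko reduction: the samarium-bound hemiacetal of C8–OH and 28 delivers hydride intramolecularly to the C6 ketone through a chair-like bicyclic transition state, setting C6 1,3-anti to C8 and leaving C8–O as the protected 2-methylglycerate.

Step 20
Reactants: 29 1,3-anti hydroxy ester
Product: 30 cis-fused α-methylene-γ-butyrolactone (4S,6S,7S,8S,10S,2′S)
Conditions: Pd(PPh3)4 (10 mol %), CO (3 bar), Et3N, MeCN, 65 °C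
Reagents that add atoms: carbon monoxide, [C-]#[O+]
Why: Palladium-catalysed carbonylative lactonisation (oxidative addition to the vinyl bromide, CO insertion, acyl capture by the only free hydroxyl, C6–OH) closes ring C; the cis relation of C6 and C7 was fixed in steps 6 and 19.

Step 21
Reactants: 30 lactone with C3-silyl alkyne
Product: 31 lactone with terminal alkyne (C2–H)
Conditions: AgNO3 (0.2 equiv), 2,6-lutidine, acetone/H2O, rt
Reagents that add atoms: none
Why: Silver-catalysed protodesilylation of the alkynylsilane runs under neutral aqueous conditions that should spare silyl ethers, acetonide, ester and methylene lactone.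

Step 22
Reactants: 31 lactone with terminal alkyne
Product: 32 C1 aldehyde (C10–OSiEt3 retained)
Conditions: (COCl)2, DMSO, CH2Cl2, −78 to −40 °C; Et3N, −78 °C to rt
Reagents that add atoms: none
Why: Under Swern conditions the chlorosulfonium reagent cleaves the primary triethylsilyl ether selectively and oxidises it directly to the aldehyde, while the tertiary silyl ether stays; the aldehyde has no α-hydrogen.

Step 23
Reactants: 32 C1 aldehyde
Product: 33 seco acid (C1 carboxylic acid, C2 alkyne terminus)
Conditions: NaClO2, NaH2PO4, 2-methylbut-2-ene, t-BuOH/H2O, 0 °C to rt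
Reagents that add atoms: sodium chlorite, [Na+].[O-]Cl=O
Why: Pinnick oxidation is selective for the aldehyde, and the scavenger keeps hypochlorite from the alkenes and the alkyne.

Step 24
Reactants: 33 seco acid
Product: 36 furanone acetonide (4S,6S,7S,8S,10S,2′S), via acid chloride 34 (not isolated), via cyclodec-2-ynone 35 (not isolated)
Conditions: Me2C=C(Cl)NMe2 (1.1 equiv), CH2Cl2, 0 °C; slow addition (12 h) to PdCl2(PPh3)2 (10 mol %), CuI (20 mol %), Et3N (3 equiv), THF (1 mM), rt; then Bu4NF/AcOH, 0 °C
Reagents that add atoms: none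
Why: Proposed new method: 34 adds oxidatively to zerovalent palladium, the copper acetylide of the C2 terminus transmetalates and reductive elimination forms C1–C2, closing ring A as cyclodec-2-ynone 35; this is the intramolecular medium-ring variant of the acyl Sonogashira coupling, the closest known types being the intermolecular coupling of pivaloyl-type acid chlorides with terminal alkynes and Sonogashira macrocyclisations to strained cycloalkynes. Fluoride then frees the C10 alkoxide, which adds to C3 of the bent ynone in a 5-endo-dig oxa-Michael closure, the known route from α′-hydroxy ynones to 3(2H)-furanones; this O–C3 bond closes ring B and, being transannular, the nine-membered oxa-bridge at the same time. Ring A closes by sp2–sp coupling out of an eleven-membered palladacycle, helped by high dilution and by two turn elements, the cis-fused lactone and the quaternary C10. No stereocentre is formed; C4, C6, C7, C8, C10 and C2′ are carried through, and acetic acid buffering keeps the propargylic C4–H from epimerising. The step needs ring closure over oligomerisation and attack of oxygen at C3 rather than at the methylene lactone, which dilution, the 1,4 placement of O and C3 within ring A and the release of alkyne strain should secure.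

Step 25
Reactants: 36 furanone acetonide
Product: 37 CNP0263764.3
Conditions: AcOH/H2O (4:1), 40 °C
Reagents that add atoms: none
Why: Acid hydrolysis of the acetonide frees the side-chain diol; the vinylogous ester of ring B, the lactone and the hindered ester are stable to aqueous acetic acid and no stereocentre is touched.

**Compound list**

1 | (R)-2-methylglycidol, [(2R)-2-methyloxiran-2-yl]methanol | OC[C@]1(C)CO1 | starting material
2 | (S)-2-methylpent-4-ene-1,2-diol | C=CC[C@](C)(O)CO | intermediate
3 | (S)-2-methyl-1,2-bis(triethylsilyloxy)pent-4-ene | C=CC[C@](C)(O[Si](CC)(CC)CC)CO[Si](CC)(CC)CC | intermediate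
4 | ozonide of 3 (3-substituted 1,2,4-trioxolane, both epimers at the acetal carbon) | O1OC(C[C@](C)(O[Si](CC)(CC)CC)CO[Si](CC)(CC)CC)OC1 | intermediate
5 | (S)-3-methyl-3,4-bis(triethylsilyloxy)butanal (fragment A, C8 aldehyde) | O=CC[C@](C)(O[Si](CC)(CC)CC)CO[Si](CC)(CC)CC | intermediate
6 | 3-bromobut-3-en-1-ol | C=C(Br)CCO | starting material
7 | 3-bromobut-3-enoic acid | C=C(Br)CC(=O)O | intermediate
8 | (R)-4-benzyloxazolidin-2-one | O=C1N[C@H](Cc2ccccc2)CO1 | starting material
9 | 3-bromobut-3-enoic pivalic anhydride | C=C(Br)CC(=O)OC(=O)C(C)(C)C | intermediate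
10 | (R)-4-benzyl-3-(3-bromobut-3-enoyl)oxazolidin-2-one (fragment B) | C=C(Br)CC(=O)N1[C@H](Cc2ccccc2)COC1=O | intermediate
11 | (Z)-dibutylboron enolate of 10 | C=C(Br)/C=C(\OB(CCCC)CCCC)N1[C@H](Cc2ccccc2)COC1=O | intermediate
12 | (R)-4-benzyl-3-[(2R,3S,5S)-2-(1-bromoethenyl)-3-hydroxy-5-methyl-5,6-bis(triethylsilyloxy)hexanoyl]oxazolidin-2-one | C=C(Br)[C@@H](C(=O)N1[C@H](Cc2ccccc2)COC1=O)[C@@H](O)C[C@](C)(O[Si](CC)(CC)CC)CO[Si](CC)(CC)CC | intermediate
13 | (2R,3S,5S)-2-(1-bromoethenyl)-3-hydroxy-N-methoxy-N,5-dimethyl-5,6-bis(triethylsilyloxy)hexanamide | C=C(Br)[C@@H](C(=O)N(C)OC)[C@@H](O)C[C@](C)(O[Si](CC)(CC)CC)CO[Si](CC)(CC)CC | intermediate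
14 | methyl (S)-3-hydroxy-2-methylpropanoate (Roche ester) | OC[C@H](C)C(=O)OC | starting material
15 | methyl (S)-3-(tert-butyldimethylsilyloxy)-2-methylpropanoate | CC(C)(C)[Si](C)(C)OC[C@H](C)C(=O)OC | intermediate
16 | (S)-3-(tert-butyldimethylsilyloxy)-2-methylpropanal | CC(C)(C)[Si](C)(C)OC[C@H](C)C=O | intermediate
17 | (R)-tert-butyl[(4,4-dibromo-2-methylbut-3-en-1-yl)oxy]dimethylsilane | CC(C)(C)[Si](C)(C)OC[C@H](C)C=C(Br)Br | intermediate
18 | lithium acetylide, (R)-4-(tert-butyldimethylsilyloxy)-3-methylbut-1-yn-1-yllithium | CC(C)(C)[Si](C)(C)OC[C@H](C)C#C[Li] | intermediate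
19 | (R)-tert-butyldimethyl{[2-methyl-4-(trimethylsilyl)but-3-yn-1-yl]oxy}silane | CC(C)(C)[Si](C)(C)OC[C@H](C)C#C[Si](C)(C)C | intermediate
20 | (R)-2-methyl-4-(trimethylsilyl)but-3-yn-1-ol | OC[C@H](C)C#C[Si](C)(C)C | intermediate
21 | (R)-(4-iodo-3-methylbut-1-yn-1-yl)trimethylsilane (fragment C) | IC[C@H](C)C#C[Si](C)(C)C | intermediate
22 | Grignard reagent of 21, (R)-[2-methyl-4-(trimethylsilyl)but-3-yn-1-yl]magnesium iodide | I[Mg]C[C@H](C)C#C[Si](C)(C)C | intermediate
23 | (3S,6R,7S,9S)-6-(1-bromoethenyl)-7-hydroxy-3,9-dimethyl-9,10-bis(triethylsilyloxy)-1-(trimethylsilyl)dec-1-yn-5-one (C6 ketone; 4S,7R,8S,10S in germacrane numbering) | C=C(Br)[C@@H](C(=O)C[C@H](C)C#C[Si](C)(C)C)[C@@H](O)C[C@](C)(O[Si](CC)(CC)CC)CO[Si](CC)(CC)CC | intermediate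
24 | (S)-2-methylglycidol, [(2S)-2-methyloxiran-2-yl]methanol | OC[C@@]1(C)CO1 | starting material
25 | (S)-3-(benzyloxy)-2-methylpropane-1,2-diol | OC[C@](C)(O)COCc1ccccc1 | intermediate
26 | (R)-4-[(benzyloxy)methyl]-2,2,4-trimethyl-1,3-dioxolane | CC1(C)OC[C@@](C)(COCc2ccccc2)O1 | intermediate
27 | (R)-(2,2,4-trimethyl-1,3-dioxolan-4-yl)methanol | CC1(C)OC[C@@](C)(CO)O1 | intermediate
28 | (S)-2,2,4-trimethyl-1,3-dioxolane-4-carbaldehyde | CC1(C)OC[C@@](C)(C=O)O1 | intermediate
29 | 1,3-anti hydroxy ester (4S,6S,7S,8S,10S,2′S): C6–OH, C8 ester of (S)-2,2,4-trimethyl-1,3-dioxolane-4-carboxylic acid, C11 vinyl bromide, C3-silyl alkyne, C1 and C10 triethylsilyl ethers | C=C(Br)[C@@H]([C@@H](O)C[C@H](C)C#C[Si](C)(C)C)[C@@H](OC(=O)[C@@]1(C)OC(C)(C)OC1)C[C@](C)(O[Si](CC)(CC)CC)CO[Si](CC)(CC)CC | intermediate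
30 | cis-fused α-methylene-γ-butyrolactone (12,6-olide; 4S,6S,7S,8S,10S,2′S) with C3-silyl alkyne and C1, C10 triethylsilyl ethers | C=C1C(=O)O[C@@H](C[C@H](C)C#C[Si](C)(C)C)[C@H]1[C@@H](OC(=O)[C@@]2(C)OC(C)(C)OC2)C[C@](C)(O[Si](CC)(CC)CC)CO[Si](CC)(CC)CC | intermediate
31 | lactone 30 with terminal alkyne (C2–H) | C=C1C(=O)O[C@@H](C[C@H](C)C#C)[C@H]1[C@@H](OC(=O)[C@@]2(C)OC(C)(C)OC2)C[C@](C)(O[Si](CC)(CC)CC)CO[Si](CC)(CC)CC | intermediate
32 | C1 aldehyde (C10–OSiEt3, terminal alkyne, lactone, C8 ester) | C=C1C(=O)O[C@@H](C[C@H](C)C#C)[C@H]1[C@@H](OC(=O)[C@@]2(C)OC(C)(C)OC2)C[C@](C)(O[Si](CC)(CC)CC)C=O | intermediate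
33 | seco acid (C1 carboxylic acid; 4S,6S,7S,8S,10S,2′S) | C=C1C(=O)O[C@@H](C[C@H](C)C#C)[C@H]1[C@@H](OC(=O)[C@@]2(C)OC(C)(C)OC2)C[C@](C)(O[Si](CC)(CC)CC)C(=O)O | intermediate
34 | acid chloride of 33 | C=C1C(=O)O[C@@H](C[C@H](C)C#C)[C@H]1[C@@H](OC(=O)[C@@]2(C)OC(C)(C)OC2)C[C@](C)(O[Si](CC)(CC)CC)C(=O)Cl | intermediate
35 | cyclodec-2-ynone: 1-oxo-10-(triethylsilyloxy)germacr-2-yn-11(13)-en-12,6-olide 8-ester (4S,6S,7S,8S,10S,2′S) | C=C1C(=O)O[C@H]2C[C@H](C)C#CC(=O)[C@](C)(C[C@H](OC(=O)[C@@]3(C)OC(C)(C)OC3)[C@@H]12)O[Si](CC)(CC)CC | intermediate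
36 | furanone acetonide: 3,10-epoxy-1-oxogermacra-2,11(13)-dien-12,6-olide 8-[(S)-2,2,4-trimethyl-1,3-dioxolane-4-carboxylate] (4S,6S,7S,8S,10S) | C=C1C(=O)O[C@H]2C[C@H](C)C3=CC(=O)[C@](C)(C[C@H](OC(=O)[C@@]4(C)OC(C)(C)OC4)[C@@H]12)O3 | intermediate
37 | CNP0263764.3: (4S,6S,7S,8S,10S)-3,10-epoxy-1-oxogermacra-2,11(13)-dien-12,6-olide 8-[(2S)-2,3-dihydroxy-2-methylpropanoate] | C=C1C(=O)O[C@H]2C[C@H](C)C3=CC(=O)[C@](C)(C[C@H](OC(=O)[C@@](C)(O)CO)[C@@H]12)O3 | target

**Count and risks**

Total steps: 25. Longest linear sequence: 14 steps (steps 8–14 and 19–25, from the Roche ester 14).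

Step 24 (Proposed new method): intermolecular coupling and oligomerisation may outrun closure of ring A, or the acyl–palladium species may lose CO before transmetalation. The fallback sets out from aldehyde 32 and uses known chemistry. Iodination of the alkyne terminus (NIS, AgNO3 cat., acetone) should give iodoalkyne aldehyde F1. Nozaki–Hiyama–Kishi ring closure (CrCl2, NiCl2 cat., THF, 2 mM) should give the ten-membered propargylic alcohol F2 as a pair of C1 epimers. Dess–Martin oxidation should then give ynone 35, and the fluoride stage of step 24 (Bu4NF/AcOH) brings the route back to 36.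

Step 19: hemiacetal formation with the α-quaternary aldehyde may be slow, so that retro-aldol cleavage or epimerisation at C7 competes with hydride transfer. The fallback sets out from 23 and 28. Pinnick oxidation of 28 should give (S)-2,2,4-trimethyl-1,3-dioxolane-4-carboxylic acid F3, and Steglich esterification of C8–OH of 23 with it (DCC, DMAP) should give acyloxy ketone F4. Corey–Bakshi–Shibata reduction ((R)-Me-CBS, catecholborane, toluene, −78 °C), with the branched C7 side as the large group, should set C6 by reagent control and return to 29.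

Step 20: oxidative addition into the hindered 1,1-disubstituted vinyl bromide may be slow, and 1,3-acyl migration from O8 to O6 under the warm basic conditions could take away the free hydroxyl. The fallback sets out from 29. Stille coupling with Bu3SnCH2OH (Pd(PPh3)4, dioxane, 80 °C) should give allylic alcohol diol F5, and MnO2 in CH2Cl2 (allylic oxidation, lactol formation with C6–OH, second oxidation) should close the methylene lactone and return to 30.

Further compounds
F1 | step 24 | iodoalkyne aldehyde (32 with C2–I) | C=C1C(=O)O[C@@H](C[C@H](C)C#CI)[C@H]1[C@@H](OC(=O)[C@@]2(C)OC(C)(C)OC2)C[C@](C)(O[Si](CC)(CC)CC)C=O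
F2 | step 24 | ten-membered propargylic alcohol (1-hydroxy analogue of 35, both C1 epimers) | C=C1C(=O)O[C@H]2C[C@H](C)C#CC(O)[C@](C)(C[C@H](OC(=O)[C@@]3(C)OC(C)(C)OC3)[C@@H]12)O[Si](CC)(CC)CC
F3 | step 19 | (S)-2,2,4-trimethyl-1,3-dioxolane-4-carboxylic acid | CC1(C)OC[C@@](C)(C(=O)O)O1
F4 | step 19 | C8 acyloxy C6 ketone (ester of 23 with F3) | C=C(Br)[C@@H](C(=O)C[C@H](C)C#C[Si](C)(C)C)[C@@H](OC(=O)[C@@]1(C)OC(C)(C)OC1)C[C@](C)(O[Si](CC)(CC)CC)CO[Si](CC)(CC)CC
F5 | step 20 | allylic alcohol diol (29 with CH2OH in place of Br at C11) | C=C(CO)[C@@H]([C@@H](O)C[C@H](C)C#C[Si](C)(C)C)[C@@H](OC(=O)[C@@]1(C)OC(C)(C)OC1)C[C@](C)(O[Si](CC)(CC)CC)CO[Si](CC)(CC)CC
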